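**Strategy.** The bis-ketal is opened at its two C–O bonds, C2–O1 (ring C) and C2–O7'' (ring F), leading back to an open-chain 1,3-diketone whose central carbon C3 carries flavan carbon C8''. The key step exploits that C2 has the oxidation level of a ketone and is flanked by the phenolic oxygens O1 and O7''; a chlorine on C3 removes the C3–H through which diketone, hemiketals and ketal would otherwise aromatise to a flavone or benzofuran. One acid treatment strips the methoxymethyl groups from O1 and O7'' and lets both oxygens add to the ring-B ketone, closing rings F and C and setting C2 from C3. The precursor is the (3S)-3-chloro diketone, benzylated at every other phenol.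

Key step: step 14

Remark on numbering: flavonoid locants are used (chromanone unit plain, ring B primed, flavan unit double-primed, ring E triple-primed); "Fl" is the (2R)-5-(benzyloxy)-2-[4-(benzyloxy)phenyl]-7-(methoxymethoxy)chroman-8-yl group.
Remark on stereochemistry: 21, 24, 25 and 26 have the same spatial arrangement at C3 and, from 24 on, a cis ring fusion; the C3 descriptor reads S, R, S and S only because CIP priorities change. The target is (2S,3S,2''R).
Remark on design: 9 and 17 are taken as commercial. Fl enters as an aryl bromide in a ketone arylation, because 2,4,6-trialkoxyphenyl groups are the non-transferred ligands of diaryliodonium salts. C3 is chlorinated without a chiral catalyst and the wanted epimer is isolated by chromatography, so no step before the key step is unprecedented. O5'' (para to C8'') stays benzylated, so the benzylic C3–Cl never sits para to a free phenol.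

**Step 1**
Reactants: 1 2,4,6-trihydroxyacetophenone; 2 benzyl bromide
Product: 3 1-[2,4-bis(benzyloxy)-6-hydroxyphenyl]ethan-1-one
Conditions: BnBr (2.05 equiv), K2CO3, DMF, 0 °C → rt
Reagents that add atoms: benzyl bromide (2), BrCc1ccccc1
Why: Williamson ether synthesis under carbonate base: the 4-OH and one ortho-OH are alkylated, whereas the last ortho-OH is locked in a hydrogen bond to the acetyl oxygen and stays free.

**Step 2**
Reactants: 3 1-[2,4-bis(benzyloxy)-6-hydroxyphenyl]ethan-1-one; 4 chloromethyl methyl ether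
Product: 5 1-[2,4-bis(benzyloxy)-6-(methoxymethoxy)phenyl]ethan-1-one
Conditions: NaH, DMF, 0 °C; MOMCl, 0 °C → rt
Reagents that add atoms: chloromethyl methyl ether (4), COCCl
Why: Williamson-type O-alkylation: NaH breaks the chelate and the phenoxide attacks the chloromethyl ether, giving the base-stable but acid-labile mask for the future O1.

**Step 3**
Reactants: 6 2,4,6-trihydroxybenzaldehyde; 4 chloromethyl methyl ether
Product: 7 2,6-dihydroxy-4-(methoxymethoxy)benzaldehyde
Conditions: MOMCl (1.0 equiv), i-Pr2NEt (1.1 equiv), THF/CH2Cl2, −20 → 0 °C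
Reagents that add atoms: chloromethyl methyl ether (4), COCCl
Why: Regioselective Williamson-type O-alkylation: the 4-OH is para to the formyl group and not chelated, hence the most acidic and accessible, so one equivalent of chloride should mark the future O7'' first (any bis-ether is removed by chromatography).

**Step 4**
Reactants: 7 2,6-dihydroxy-4-(methoxymethoxy)benzaldehyde; 2 benzyl bromide
Product: 8 2-(benzyloxy)-6-hydroxy-4-(methoxymethoxy)benzaldehyde
Conditions: BnBr (1.05 equiv), K2CO3, acetone, rt → 40 °C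
Reagents that add atoms: benzyl bromide (2), BrCc1ccccc1
Why: Williamson ether synthesis: one of the two equivalent ortho-hydroxyls (the future O5'') is benzylated, and the survivor (the future O1'') is then held in a strong hydrogen bond to the formyl oxygen and does not react under carbonate.

**Step 5**
Reactants: 8 2-(benzyloxy)-6-hydroxy-4-(methoxymethoxy)benzaldehyde; 9 1-[4-(benzyloxy)phenyl]ethan-1-one
Product: 10 (E)-3-[2-(benzyloxy)-6-hydroxy-4-(methoxymethoxy)phenyl]-1-[4-(benzyloxy)phenyl]prop-2-en-1-one
Conditions: KOH (50% aq.), EtOH, rt; AcOH to pH 6 at 0 °C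
Reagents that add atoms: none
Why: Claisen–Schmidt condensation: the ketone enolate adds to the aldehyde and the aldol loses water to the conjugated (E)-enone, the ortho-phenoxide only slowing the addition.

**Step 6**
Reactants: 10 (E)-chalcone
Product: 11 3-[2-(benzyloxy)-6-hydroxy-4-(methoxymethoxy)phenyl]-1-[4-(benzyloxy)phenyl]propan-1-one
Conditions: H2 (1 atm), RhCl(PPh3)3 (5 mol%), toluene/EtOH (1:1), 40 °C
Reagents that add atoms: none
Why: Homogeneous hydrogenation of the enone C=C catalysed by RhCl(PPh3)3; this catalyst does not cleave aryl benzyl ethers or reduce the aryl ketone.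

**Step 7**
Reactants: 11 saturated ketone
Product: 12 (1S)-3-[2-(benzyloxy)-6-hydroxy-4-(methoxymethoxy)phenyl]-1-[4-(benzyloxy)phenyl]propan-1-ol
Conditions: RuCl(p-cymene)[(S,S)-TsDPEN] (2 mol%), HCO2H/Et3N (5:2), EtOAc, 35 °C
Reagents that add atoms: none
Why: Noyori asymmetric transfer hydrogenation of an aryl alkyl ketone: the hydride formed from RuCl(p-cymene)[(S,S)-TsDPEN] differentiates aryl from the CH2 chain and delivers hydrogen to the face that gives the (S)-carbinol, the sense established for acetophenone-type ketones.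

**Step 8**
Reactants: 12 (S)-carbinol
Product: 13 (2R)-5-(benzyloxy)-2-[4-(benzyloxy)phenyl]-7-(methoxymethoxy)chromane
Conditions: PPh3, DIAD, toluene, 0 °C → rt
Reagents that add atoms: none
Why: Intramolecular Mitsunobu etherification: the phenol displaces the phosphonium-activated benzylic oxygen in an SN2 step with inversion, turning the (S)-carbinol into the (2R)-flavan; toluene at low temperature disfavours ionisation of the p-alkoxybenzylic centre.

**Step 9**
Reactants: 13 (2R)-flavan; 14 N-bromosuccinimide
Product: 15 (2R)-5-(benzyloxy)-2-[4-(benzyloxy)phenyl]-8-bromo-7-(methoxymethoxy)chromane (Fl–Br)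
Conditions: NBS (1.0 equiv), CH2Cl2, −78 → −40 °C, dark
Reagents that add atoms: N-bromosuccinimide (14), O=C1CCC(=O)N1Br
Why: Electrophilic aromatic bromination of a phloroglucinol triether: C8'', next to the tied-back ring oxygen, is less hindered than C6'' between two open ether groups, the regioselectivity usual for 5,7-di-O-alkylflavans.

**Step 10**
Reactants: 5 ring-A methyl ketone; 15 Fl–Br
Product: 16 1-[2,4-bis(benzyloxy)-6-(methoxymethoxy)phenyl]-2-Fl-ethan-1-one
Conditions: Pd2(dba)3 (2.5 mol%), XPhos (6 mol%), NaOtBu (2.2 equiv), toluene, 80 °C; 5 in 1.3-fold excess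
Reagents that add atoms: none
Why: α-Arylation of a methyl ketone enolate by an aryl bromide under Pd2(dba)3/XPhos catalysis (Buchwald–Hartwig-type ketone arylation): the bulky biarylphosphine permits oxidative addition to the hindered electron-rich bromide and fast reductive elimination, and the congested product enolate should not be arylated twice.

**Step 11**
Reactants: 16 deoxybenzoin; 17 4-(benzyloxy)benzaldehyde
Product: 18 1-[2,4-bis(benzyloxy)-6-(methoxymethoxy)phenyl]-3-[4-(benzyloxy)phenyl]-2-Fl-3-hydroxypropan-1-one (diastereomer mixture at the two new centres)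
Conditions: LiN(SiMe3)2, THF, −78 °C; then 17; AcOH, −78 °C
Reagents that add atoms: none
Why: Aldol addition of a preformed lithium enolate: the C3–C2 bond can only form at carbon (no O-acylation as in a Claisen route), a cold acidic quench forestalls retro-aldol and dehydration, and the two new stereocentres are erased in steps 12 and 13.

**Step 12**
Reactants: 18 aldol
Product: 19 1-[2,4-bis(benzyloxy)-6-(methoxymethoxy)phenyl]-3-[4-(benzyloxy)phenyl]-2-Fl-propane-1,3-dione
Conditions: Dess–Martin periodinane, CH2Cl2, 0 °C → rt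
Reagents that add atoms: none
Why: Dess–Martin oxidation of the secondary p-alkoxybenzylic alcohol to the ketone under non-basic conditions that cannot trigger retro-aldol cleavage.

**Step 13**
Reactants: 19 2-aryl-1,3-diketone; 20 N-chlorosuccinimide
Product: 21 (3S)-chloro diketone: 2-chloro derivative of 19 with S configuration at the chlorinated carbon
Conditions: NaH, THF, 0 °C; NCS (1.05 equiv), −40 → 0 °C; AcOH; preparative HPLC (silica)
Reagents that add atoms: N-chlorosuccinimide (20), O=C1CCC(=O)N1Cl
Why: Electrophilic α-chlorination of a preformed 1,3-diketone enolate, which outcompetes the electron-rich ring D for one equivalent of N-chlorosuccinimide; the remote C2'' centre cannot bias the enolate faces, so both C3 epimers should form and the (3S) epimer 21 is isolated by chromatography, its (3R) epimer not being carried forward.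

**Step 14**
Reactants: 21 (3S)-chloro diketone
Product: 24 (2S,3R,2''R)-3-chloro-5,7,4',5'',4'''-penta-O-benzyl bis-ketal, via bis-phenol 22 (not isolated), via hemiketal 23 (not isolated)
Conditions: HCl (ca. 0.5 M, from 4 M HCl in dioxane), MeOH/CH2Cl2 (1:2), 0 °C → rt; pH 7 buffer work-up
Reagents that add atoms: none
Why: HCl cleaves the two methoxymethyl ethers (methanol carries the CH2 unit away as dimethoxymethane, so no electrophile is left to attack ring D) and frees bis-phenol 22; O7'' adds to the ring-B ketone C2 in a 5-exo-trig closure of ring F to give hemiketal 23, which loses water to an oxocarbenium ion stabilised by O7'' and ring B, and O1 adds to this ion in a 6-exo-trig closure of ring C. The closest known reaction type is the acid-catalysed double ketalisation of a ketone by two tethered phenols, as used for bisbenzannulated ketals and spiroketals. C2 is the only new stereocentre and is controlled by C3: rings F and C share the C2–C3 bond and can only be cis-fused, so ring B must end up on the side of the chlorine, which gives (2S,3R). The step needs the bis-ketal to be the only sink, and the chlorine secures this because no intermediate has a C3–H to lose on the way to a flavone or a benzofuran, while addition of O7'' to the other ketone C4 is reversible and leads nowhere since O1 cannot reach C4, and either order of the two additions ends at 24. Dilute HCl rather than a strong carboxylic acid is chosen to spare the p-alkoxybenzylic C2''–O1'' ether and the benzyl ethers, and base is kept out of the work-up because a phenoxide next to the chloro diketone could expel chloride or start a retro-Claisen cleavage.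

**Step 15**
Reactants: 24 chloro bis-ketal
Product: 25 (2S,3S,2''R)-5,7,4',5'',4'''-penta-O-benzyl bis-ketal
Conditions: (Me3Si)3SiH (2 equiv), AIBN (0.2 equiv), degassed toluene, 80 °C
Reagents that add atoms: none
Why: Radical chain dehalogenation: the silyl radical abstracts chlorine from the α-keto benzylic carbon and the C3 radical takes hydrogen from the excess silane on the only face that keeps the ring fusion cis, so C2 dictates (3S), and no enolate is formed that could expel a ketal oxygen.

**Step 16**
Reactants: 25 penta-O-benzyl bis-ketal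
Product: 26 target, (2S,3S,2''R)
Conditions: H2 (1 atm), Pd(OH)2/C, THF/MeOH, rt; filtration, no base
Reagents that add atoms: none
Why: Hydrogenolysis of five aryl benzyl ethers over Pd(OH)2/C under neutral conditions; the diaryl ketal, the aryl ketone and the flavan C2''–O bond should survive short exposure at 1 atm, as in deprotections of benzylated A-type proanthocyanidins, and no stereocentre is touched.

**Compound list**

1 | 2,4,6-trihydroxyacetophenone | CC(=O)c1c(O)cc(O)cc1O | starting material
2 | benzyl bromide | BrCc1ccccc1 | starting material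
3 | 1-[2,4-bis(benzyloxy)-6-hydroxyphenyl]ethan-1-one | CC(=O)c1c(O)cc(OCc9ccccc9)cc1OCc9ccccc9 | intermediate
4 | chloromethyl methyl ether | COCCl | starting material
5 | 1-[2,4-bis(benzyloxy)-6-(methoxymethoxy)phenyl]ethan-1-one | CC(=O)c1c(OCOC)cc(OCc9ccccc9)cc1OCc9ccccc9 | intermediate
6 | 2,4,6-trihydroxybenzaldehyde | O=Cc1c(O)cc(O)cc1O | starting material
7 | 2,6-dihydroxy-4-(methoxymethoxy)benzaldehyde | O=Cc1c(O)cc(OCOC)cc1O | intermediate
8 | 2-(benzyloxy)-6-hydroxy-4-(methoxymethoxy)benzaldehyde | O=Cc1c(O)cc(OCOC)cc1OCc9ccccc9 | intermediate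
9 | 1-[4-(benzyloxy)phenyl]ethan-1-one | CC(=O)c1ccc(OCc9ccccc9)cc1 | starting material
10 | (E)-3-[2-(benzyloxy)-6-hydroxy-4-(methoxymethoxy)phenyl]-1-[4-(benzyloxy)phenyl]prop-2-en-1-one | O=C(/C=C/c1c(O)cc(OCOC)cc1OCc9ccccc9)c1ccc(OCc9ccccc9)cc1 | intermediate
11 | 3-[2-(benzyloxy)-6-hydroxy-4-(methoxymethoxy)phenyl]-1-[4-(benzyloxy)phenyl]propan-1-one | O=C(CCc1c(O)cc(OCOC)cc1OCc9ccccc9)c1ccc(OCc9ccccc9)cc1 | intermediate
12 | (1S)-3-[2-(benzyloxy)-6-hydroxy-4-(methoxymethoxy)phenyl]-1-[4-(benzyloxy)phenyl]propan-1-ol | O[C@@H](CCc1c(O)cc(OCOC)cc1OCc9ccccc9)c1ccc(OCc9ccccc9)cc1 | intermediate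
13 | (2R)-5-(benzyloxy)-2-[4-(benzyloxy)phenyl]-7-(methoxymethoxy)chromane | COCOc1cc(OCc9ccccc9)c2c(c1)O[C@@H](c1ccc(OCc9ccccc9)cc1)CC2 | intermediate
14 | N-bromosuccinimide | O=C1CCC(=O)N1Br | starting material
15 | (2R)-5-(benzyloxy)-2-[4-(benzyloxy)phenyl]-8-bromo-7-(methoxymethoxy)chromane | COCOc1cc(OCc9ccccc9)c2c(c1Br)O[C@@H](c1ccc(OCc9ccccc9)cc1)CC2 | intermediate
16 | 1-[2,4-bis(benzyloxy)-6-(methoxymethoxy)phenyl]-2-Fl-ethan-1-one | COCOc1cc(OCc9ccccc9)c2c(c1CC(=O)c1c(OCOC)cc(OCc9ccccc9)cc1OCc9ccccc9)O[C@@H](c1ccc(OCc9ccccc9)cc1)CC2 | intermediate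
17 | 4-(benzyloxy)benzaldehyde | O=Cc1ccc(OCc9ccccc9)cc1 | starting material
18 | aldol: 3-hydroxy-3-[4-(benzyloxy)phenyl]-2-Fl-1-[2,4-bis(benzyloxy)-6-(methoxymethoxy)phenyl]propan-1-one, diastereomer mixture | COCOc1cc(OCc9ccccc9)c2c(c1C(C(O)c1ccc(OCc9ccccc9)cc1)C(=O)c1c(OCOC)cc(OCc9ccccc9)cc1OCc9ccccc9)O[C@@H](c1ccc(OCc9ccccc9)cc1)CC2 | intermediate
19 | 1-[2,4-bis(benzyloxy)-6-(methoxymethoxy)phenyl]-3-[4-(benzyloxy)phenyl]-2-Fl-propane-1,3-dione | COCOc1cc(OCc9ccccc9)c2c(c1C(C(=O)c1c(OCOC)cc(OCc9ccccc9)cc1OCc9ccccc9)C(=O)c1ccc(OCc9ccccc9)cc1)O[C@@H](c1ccc(OCc9ccccc9)cc1)CC2 | intermediate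
20 | N-chlorosuccinimide | O=C1CCC(=O)N1Cl | starting material
21 | (3S)-chloro diketone: 2-chloro-19, S at the chlorinated carbon (key-step precursor) | COCOc1cc(OCc9ccccc9)c2c(c1[C@@](C(=O)c3c(OCOC)cc(OCc9ccccc9)cc3OCc9ccccc9)(C(=O)c3ccc(OCc9ccccc9)cc3)Cl)O[C@@H](c1ccc(OCc9ccccc9)cc1)CC2 | intermediate
22 | bis-phenol: 21 with O1–H and O7''–H free | Oc1cc(OCc9ccccc9)c2c(c1[C@@](C(=O)c3c(O)cc(OCc9ccccc9)cc3OCc9ccccc9)(C(=O)c3ccc(OCc9ccccc9)cc3)Cl)O[C@@H](c1ccc(OCc9ccccc9)cc1)CC2 | intermediate
23 | hemiketal: ring F closed (O7''–C2), C2–OH of either configuration, O1–H free | OC1(c2ccc(OCc9ccccc9)cc2)Oc2cc(OCc9ccccc9)c3c(c2[C@@]1(Cl)C(=O)c1c(O)cc(OCc9ccccc9)cc1OCc9ccccc9)O[C@@H](c1ccc(OCc9ccccc9)cc1)CC3 | intermediate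
24 | (2S,3R,2''R)-3-chloro-5,7,4',5'',4'''-penta-O-benzyl bis-ketal (key-step product) | O=C1c2c(OCc9ccccc9)cc(OCc9ccccc9)cc2O[C@@]2(c3ccc(OCc9ccccc9)cc3)Oc3cc(OCc9ccccc9)c4c(c3[C@@]12Cl)O[C@@H](c1ccc(OCc9ccccc9)cc1)CC4 | intermediate
25 | (2S,3S,2''R)-5,7,4',5'',4'''-penta-O-benzyl bis-ketal | O=C1c2c(OCc9ccccc9)cc(OCc9ccccc9)cc2O[C@@]2(c3ccc(OCc9ccccc9)cc3)Oc3cc(OCc9ccccc9)c4c(c3[C@@H]12)O[C@@H](c1ccc(OCc9ccccc9)cc1)CC4 | intermediate
26 | target, (2S,3S,2''R): 5,7-dihydroxy-2-(4-hydroxyphenyl)chroman-4-one joined C3–C8'' and C2–O7'' to (2R)-5-hydroxy-2-(4-hydroxyphenyl)chromane, rings F and C cis-fused | O=C1c2c(O)cc(O)cc2O[C@@]2(c3ccc(O)cc3)Oc3cc(O)c4c(c3[C@@H]12)O[C@@H](c1ccc(O)cc1)CC4 | target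

**Totals and risks**

Total: 16 steps. Longest linear sequence: 14 steps (steps 3 to 16, from 6).

Step 14 (key step). The tertiary benzylic C3–Cl bond, activated by the three oxygens of ring D, may ionise or be solvolysed by methanol before or after ring closure. The blocking group is then lost and C3 is substituted or the system aromatises; the cascade may also stall at the hemiketal. The fallback sets out from 19 and comes back at 25. The sodium enolate of 19 is sulfenylated with N-(phenylthio)succinimide to give the (3S)-phenylthio diketone F1 and its C3 epimer, the (3R)-phenylthio diketone F2, which are separated as in step 13. The acid treatment of step 14 then converts F1 into the 3-phenylthio bis-ketal F3; sulfur blocks C3 equally well but does not leave as an anion. Bu3SnH/AIBN in toluene at 80 °C cleaves the α-keto C–S bond with the same cis delivery of hydrogen and gives 25.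

Step 13. The enolate faces are not discriminated, so about half of the material is expected to go to the unwanted epimer, and the two open-chain epimers, which differ only in the relation of C3 to the distant C2'', may not separate; over-chlorination at C6'' of ring D is a second concern. The fallback sets out from 19 and comes back at 24. Diketone 19 is chlorinated as in step 13 but the epimers are not separated, so that 21 is carried on together with its C3 epimer, the (3R)-chloro diketone F4. The mixture is taken through the step 14 conditions, which turn F4 into the (2R,3S,2''R)-chloro bis-ketal F5, and the sorting is moved to the rigid polycycles, where 24 is separated from F5 by chromatography or crystallisation.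

Step 10. Oxidative addition into the di-ortho-oxygenated bromide may be slow, so that protodebromination and self-condensation of the hindered ketone take over. The fallback sets out from 15 (with 9 and 6) and comes back at 19. The unhindered ketone 9 is arylated with 15 under the same type of catalysis to give the deoxybenzoin 1-[4-(benzyloxy)phenyl]-2-Fl-ethan-1-one F6. Aldehyde 6 is benzylated twice (BnBr, K2CO3) to 2,4-bis(benzyloxy)-6-hydroxybenzaldehyde F7 and capped (NaH, MOMCl) to 2,4-bis(benzyloxy)-6-(methoxymethoxy)benzaldehyde F8. The lithium enolate of F6 is added to F8 to give the aldol F9, and Dess–Martin oxidation gives 19.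

**Further compounds**

F1 | step 14 | (3S)-phenylthio diketone, 2-(phenylsulfanyl)-19 | COCOc1cc(OCc9ccccc9)c2c(c1[C@@](C(=O)c3c(OCOC)cc(OCc9ccccc9)cc3OCc9ccccc9)(C(=O)c3ccc(OCc9ccccc9)cc3)Sc5ccccc5)O[C@@H](c1ccc(OCc9ccccc9)cc1)CC2
F2 | step 14 | (3R)-phenylthio diketone, C3 epimer of F1 | COCOc1cc(OCc9ccccc9)c2c(c1[C@](C(=O)c3c(OCOC)cc(OCc9ccccc9)cc3OCc9ccccc9)(C(=O)c3ccc(OCc9ccccc9)cc3)Sc5ccccc5)O[C@@H](c1ccc(OCc9ccccc9)cc1)CC2
F3 | step 14 | (2S,3R,2''R)-3-(phenylsulfanyl)-penta-O-benzyl bis-ketal | O=C1c2c(OCc9ccccc9)cc(OCc9ccccc9)cc2O[C@@]2(c3ccc(OCc9ccccc9)cc3)Oc3cc(OCc9ccccc9)c4c(c3[C@@]12Sc5ccccc5)O[C@@H](c1ccc(OCc9ccccc9)cc1)CC4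
F4 | step 13 | (3R)-chloro diketone, C3 epimer of 21 | COCOc1cc(OCc9ccccc9)c2c(c1[C@](C(=O)c3c(OCOC)cc(OCc9ccccc9)cc3OCc9ccccc9)(C(=O)c3ccc(OCc9ccccc9)cc3)Cl)O[C@@H](c1ccc(OCc9ccccc9)cc1)CC2
F5 | step 13 | (2R,3S,2''R)-3-chloro-penta-O-benzyl bis-ketal | O=C1c2c(OCc9ccccc9)cc(OCc9ccccc9)cc2O[C@]2(c3ccc(OCc9ccccc9)cc3)Oc3cc(OCc9ccccc9)c4c(c3[C@]12Cl)O[C@@H](c1ccc(OCc9ccccc9)cc1)CC4
F6 | step 10 | 1-[4-(benzyloxy)phenyl]-2-Fl-ethan-1-one | COCOc1cc(OCc9ccccc9)c2c(c1CC(=O)c1ccc(OCc9ccccc9)cc1)O[C@@H](c1ccc(OCc9ccccc9)cc1)CC2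
F7 | step 10 | 2,4-bis(benzyloxy)-6-hydroxybenzaldehyde | O=Cc1c(O)cc(OCc9ccccc9)cc1OCc9ccccc9
F8 | step 10 | 2,4-bis(benzyloxy)-6-(methoxymethoxy)benzaldehyde | O=Cc1c(OCOC)cc(OCc9ccccc9)cc1OCc9ccccc9
F9 | step 10 | aldol: 3-hydroxy-3-[2,4-bis(benzyloxy)-6-(methoxymethoxy)phenyl]-2-Fl-1-[4-(benzyloxy)phenyl]propan-1-one, diastereomer mixture | COCOc1cc(OCc9ccccc9)c2c(c1C(C(=O)c1ccc(OCc9ccccc9)cc1)C(O)c1c(OCOC)cc(OCc9ccccc9)cc1OCc9ccccc9)O[C@@H](c1ccc(OCc9ccccc9)cc1)CC2
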